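The oxolane ring (C1, O2, C3, C4, spiro C5) is cut at O2–C1 and C4–C5. O2–C3–C4 then is an enantiopure trans-2-aryl-3-vinyloxirane (vinyl = masked C4 hydroxymethyl), and C1=C5 is the exocyclic alkene of a β-aryloxy p-quinone methide. Pd(0) inserts this C=C into the allylic C4–O bond. The three-membered ring grows by two carbons, the transient phenolate is dearomatised at C5, and the dienone, the quaternary spiro centre and C1 arise in one operation. The step exploits that C5 lies para to the C8 carbonyl, so that C1 is a 1,6-acceptor and C5 a phenolate carbon nucleophile. A removable bromine at C10 steers both new stereocentres.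

Key step: step 11

Remark on numbering and supply: locants follow 2-oxaspiro[4.5]deca-6,9-dien-8-one (C1 = CH with the aryloxy side chain, O2, C3 = CH-aryl, C4 = CH-CH2OH, C5 = spiro carbon, C6=C7(OMe), C8 = C=O, C9=C10). 6-Bromovanillin, methyl dihydroferulate, diethyl allylphosphonate, (R)-4-benzyl-2-oxazolidinone and the D-fructose-derived Shi ketone are taken as commercial.

Step 1
Reactants: 1 vanillin
Product: 2 O-TIPS-vanillin
Conditions: TIPSCl, imidazole, DMF, rt
Reagents that add atoms: triisopropylsilyl chloride, CC(C)[Si](Cl)(C(C)C)C(C)C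
Why: Imidazole-promoted O-silylation of the only hydroxyl group; the aryl TIPS ether tolerates the basic, oxidative, Pd(0) and hydride steps ahead and falls with fluoride at the end.

Step 2
Reactants: 2 O-TIPS-vanillin; 3 diethyl allylphosphonate
Product: 4 (E)-1-aryl-1,3-butadiene
Conditions: 3, n-BuLi, THF, −78 °C; then 2, then DMPU, −78 °C → rt
Reagents that add atoms: none
Why: Horner–Wadsworth–Emmons olefination with the α-lithiated allylphosphonate, in which the polar co-solvent drives the elimination and the reversible addition funnels to the (E)-1-aryl-1,3-diene.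

Step 3
Reactants: 4 (E)-1-aryl-1,3-butadiene
Product: 5 (2R,3R)-2-aryl-3-vinyloxirane
Conditions: D-fructose-derived Shi ketone (30 mol %), Oxone, K2CO3, Bu4NHSO4 (cat.), MeCN–DMM / Na2B4O7–Na2EDTA buffer (pH ca. 10.5), −5 to 0 °C; cold extraction, Et3N-deactivated SiO2, stored cold
Reagents that add atoms: Oxone (potassium peroxymonosulfate), [K+].[O-]S(=O)(=O)OO
Why: Shi asymmetric epoxidation: the fructose-derived dioxirane reacts with the trans-disubstituted electron-rich styrenyl alkene and not with the terminal vinyl group, and the spiro transition state delivers oxygen to the same face as in trans-β-methylstyrene, which sets both oxirane carbons as (2R,3R), that is the later C3 and C4.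

Step 4
Reactants: 6 methyl dihydroferulate; 7 bromoacetic acid
Product: 8 aryloxyacetic acid
Conditions: NaH (2.1 equiv), THF–DMF, 0 → 50 °C; then 1 M HCl
Reagents that add atoms: none
Why: Williamson ether synthesis between the sodium phenoxide and sodium bromoacetate, with the hydride consumed by the two acidic protons so that the methyl ester is left alone.

Step 5
Reactants: 8 aryloxyacetic acid; 9 (R)-4-benzyl-2-oxazolidinone
Product: 10 N-(aryloxyacetyl)oxazolidinone
Conditions: DCC, DMAP (cat.), CH2Cl2, 0 °C → rt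
Reagents that add atoms: none
Why: Carbodiimide/DMAP (Steglich-type) N-acylation of the oxazolidinone by the acid, which installs the auxiliary without touching the methyl ester.

Step 6
Reactants: 11 6-bromovanillin
Product: 12 O-MOM-6-bromovanillin
Conditions: MOMCl, i-Pr2NEt, CH2Cl2, 0 °C → rt
Reagents that add atoms: chloromethyl methyl ether, COCCl
Why: O-alkylation of the phenol gives an acetal that survives boron triflate, borohydride and silylation and is later removed by the same reagent that activates the benzylic position.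

Step 7
Reactants: 10 N-(aryloxyacetyl)oxazolidinone; 12 O-MOM-6-bromovanillin
Product: 14 Evans syn-aldol adduct (2R,3S; auxiliary 4R), via dibutylboron Z-enolate 13 (not isolated)
Conditions: 10, Bu2BOTf, Et3N, CH2Cl2, −78 → 0 °C; then 12, −78 → 0 °C; pH 7 buffer, MeOH, 30% H2O2, 0 °C
Reagents that add atoms: none
Why: Evans syn-aldol reaction: soft enolisation affects only the imide and gives the Z-boron enolate, whose Zimmerman–Traxler transition state with the benzyl group of the (R)-auxiliary shielding one face sets the aryloxy-bearing carbon as (2R) (the later side-chain stereocentre) and the carbinol carbon as (3S), the latter being erased in step 10.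

Step 8
Reactants: 14 Evans syn-aldol adduct
Product: 15 (1S,2S)-triol
Conditions: LiBH4 (5 equiv), MeOH (5 equiv), THF, 0 °C → rt
Reagents that add atoms: none
Why: Lithium borohydride reduction cleaves the imide to the primary alcohol with release of the auxiliary and reduces the methyl ester in the same operation, while aryl bromide, MOM acetal and both stereocentres are inert.

Step 9
Reactants: 15 (1S,2S)-triol
Product: 16 bis-TBDPS ether with free benzylic alcohol
Conditions: TBDPSCl (2.1 equiv), imidazole, CH2Cl2–DMF, 0 °C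
Reagents that add atoms: tert-butyl(chloro)diphenylsilane, CC(C)(C)[Si](Cl)(c1ccccc1)c1ccccc1
Why: Sterically controlled silylation: the bulky chlorosilane reacts with the two primary alcohols and leaves the hindered secondary benzylic alcohol next to the ortho-bromoarene free.

Step 10
Reactants: 16 bis-TBDPS ether
Product: 18 E-configured bromo quinone methide (side-chain carbon R) kept as a dried CH2Cl2 solution, via benzylic bromide 17 (not isolated)
Conditions: TMSBr (3 equiv), CH2Cl2, 0 °C, 15 min; cold sat. aq NaHCO3 wash, Na2SO4; solution used at once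
Reagents that add atoms: none
Why: Bromotrimethylsilane turns the electron-rich benzylic alcohol into the bromide and cleaves the aryl MOM acetal to the aryl TMS ether, and the bicarbonate wash hydrolyses the latter and triggers 1,6-elimination of HBr (the standard generation of lignin-type p-quinone methides); allylic strain with the ortho bromine should enforce the E geometry, the benzylic stereocentre is deleted on purpose and the aryloxy-bearing centre is untouched.

Step 11
Reactants: 18 bromo quinone methide; 5 (2R,3R)-2-aryl-3-vinyloxirane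
Product: 19 10-bromo-4-vinyl spirodienone (1S,3S,4S,5R; side chain 1S)
Conditions: Pd2(dba)3·CHCl3 (2.5 mol %) and DPEphos (5.5 mol %) premixed so that no free phosphine meets 18, 5 (1.3 equiv), CH2Cl2–THF, 0 °C → rt, Ar
Reagents that add atoms: none
Why: Pd(0) ionises the allylic C4–O bond of oxirane 5 with inversion and leaves the C3–O bond untouched; the π-allylpalladium alkoxide adds through O2 to the exocyclic carbon (C1) of 18 in a reversible oxa-1,6-addition, and the para carbon (C5) of the phenolate so formed attacks the internal allyl terminus C4 anti to palladium, so that C1=C5 is inserted into the C4–O bond and the three-membered ring becomes the oxolane. The closest known reaction type is the palladium-catalysed 1,6-conjugate addition/annulation (formal [3+2]) of vinyl epoxides with p-quinone methides to 2-oxaspiro[4.5]deca-6,9-dien-8-ones. The single ring closure is a 5-exo attack on the π-allyl unit (the vinyl group stays exocyclic), preferred over the 7-endo attack at the CH2 terminus. C3 keeps the oxirane configuration, and C4 is formed with net retention (double inversion), which is also the trans-3,4 arrangement favoured if the allyl faces equilibrate. C5 and C1 are controlled by the C10 bromine, which lies in the plane of the six-membered ring and leans over one face of the closing oxolane: closure should go through the rotamer with Br anti to the C4 vinyl group, and because the O2–C1 bond forms reversibly only the C1 epimer whose side chain also avoids Br should cyclise (Curtin–Hammett), which places C6=C7(OMe), vinyl group and side chain on one face. The step needs C- over O-allylation and oxirane ionisation over C–Br insertion: the para oxygen cannot reach the allyl unit, the ring positions next to C5 are meta to the phenolate oxygen and hence not nucleophilic, and ionisation of the strained allylic C–O bond at 0–25 °C is far faster than oxidative addition to an electron-rich aryl or hindered vinyl bromide.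

Step 12
Reactants: 19 10-bromo-4-vinyl spirodienone
Product: 20 4-vinyl spirodienone (1S,3S,4S,5S; side chain 1S)
Conditions: Pd(PPh3)4 (5 mol %), Bu3SnH (1.1 equiv, slow addition), THF, rt
Reagents that add atoms: none
Why: Palladium-catalysed hydrodehalogenation (oxidative addition into the activated β-bromoenone C–Br bond, tin-to-palladium hydride transfer, reductive elimination) removes the control element without changing a stereocentre, simple alkenes and silyl ethers being inert.

Step 13
Reactants: 20 4-vinyl spirodienone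
Product: 22 spirodienone C4-carbaldehyde, via vicinal diol 21 (not isolated)
Conditions: OsO4 (2 mol %), NaIO4 (4 equiv), 2,6-lutidine, dioxane–H2O, rt
Reagents that add atoms: osmium tetroxide, O=[Os](=O)(=O)=O; sodium periodate, [Na+].[O-]I(=O)(=O)=O
Why: Lemieux–Johnson oxidation: osmium tetroxide dihydroxylates the only unconjugated monosubstituted alkene in preference to the electron-poor and hindered dienone double bonds, periodate cleaves the diol, and lutidine keeps the medium neutral so that C4 does not epimerise.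

Step 14
Reactants: 22 spirodienone C4-carbaldehyde
Product: 23 tris-silylated target
Conditions: NaBH4 (1 equiv), CH2Cl2–MeOH, −78 °C; sat. aq NH4Cl
Reagents that add atoms: none
Why: Chemoselective borohydride reduction at low temperature, where an aldehyde is reduced far faster than the cross-conjugated α-methoxy dienone carbonyl.

Step 15
Reactants: 23 tris-silylated target
Product: 24 CNP0252711.1
Conditions: TBAF/AcOH (1:1, 5 equiv), THF, 0 °C → rt
Reagents that add atoms: none
Why: Fluoride-induced cleavage of all three silyl ethers, buffered with acetic acid so that neither phenoxide-triggered opening of the C3–O2 bond nor acid-induced dienone–phenol rearrangement can set in.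

Compound list
1 | vanillin | O=Cc1ccc(O)c(OC)c1 | starting material
2 | 3-methoxy-4-(triisopropylsilyloxy)benzaldehyde | O=Cc1ccc(O[Si](C(C)C)(C(C)C)C(C)C)c(OC)c1 | intermediate
3 | diethyl allylphosphonate | C=CCP(=O)(OCC)OCC | starting material
4 | (E)-1-[3-methoxy-4-(triisopropylsilyloxy)phenyl]buta-1,3-diene | C=C/C=C/c1ccc(O[Si](C(C)C)(C(C)C)C(C)C)c(OC)c1 | intermediate
5 | (2R,3R)-2-[3-methoxy-4-(triisopropylsilyloxy)phenyl]-3-vinyloxirane (trans) | C=C[C@H]1O[C@@H]1c1ccc(O[Si](C(C)C)(C(C)C)C(C)C)c(OC)c1 | intermediate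
6 | methyl 3-(4-hydroxy-3-methoxyphenyl)propanoate (methyl dihydroferulate) | COC(=O)CCc1ccc(O)c(OC)c1 | starting material
7 | bromoacetic acid | OC(=O)CBr | starting material
8 | 2-[2-methoxy-4-(3-methoxy-3-oxopropyl)phenoxy]acetic acid | COC(=O)CCc1ccc(OCC(=O)O)c(OC)c1 | intermediate
9 | (R)-4-benzyl-1,3-oxazolidin-2-one | O=C1N[C@H](Cc2ccccc2)CO1 | starting material
10 | methyl 3-[4-[2-[(4R)-4-benzyl-2-oxo-1,3-oxazolidin-3-yl]-2-oxoethoxy]-3-methoxyphenyl]propanoate | COC(=O)CCc1ccc(OCC(=O)N2[C@H](Cc3ccccc3)COC2=O)c(OC)c1 | intermediate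
11 | 2-bromo-4-hydroxy-5-methoxybenzaldehyde (6-bromovanillin) | O=Cc1cc(OC)c(O)cc1Br | starting material
12 | 2-bromo-5-methoxy-4-(methoxymethoxy)benzaldehyde | O=Cc1cc(OC)c(OCOC)cc1Br | intermediate
13 | (Z)-dibutylboron enolate of 10 (O–B and O–aryl cis) | CCCCB(CCCC)O/C(=C\Oc1ccc(CCC(=O)OC)cc1OC)N1[C@H](Cc2ccccc2)COC1=O | intermediate
14 | (4R)-4-benzyl-3-[(2R,3S)-3-[2-bromo-5-methoxy-4-(methoxymethoxy)phenyl]-3-hydroxy-2-[2-methoxy-4-(3-methoxy-3-oxopropyl)phenoxy]propanoyl]-1,3-oxazolidin-2-one | COCOc1cc(Br)c(cc1OC)[C@H](O)[C@H](C(=O)N1[C@H](Cc2ccccc2)COC1=O)Oc1ccc(CCC(=O)OC)cc1OC | intermediate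
15 | (1S,2S)-1-[2-bromo-5-methoxy-4-(methoxymethoxy)phenyl]-2-[4-(3-hydroxypropyl)-2-methoxyphenoxy]propane-1,3-diol | COCOc1cc(Br)c(cc1OC)[C@H](O)[C@H](CO)Oc1ccc(CCCO)cc1OC | intermediate
16 | (1S,2S)-1-[2-bromo-5-methoxy-4-(methoxymethoxy)phenyl]-3-(tert-butyldiphenylsilyloxy)-2-[4-[3-(tert-butyldiphenylsilyloxy)propyl]-2-methoxyphenoxy]propan-1-ol | COCOc1cc(Br)c(cc1OC)[C@H](O)[C@H](CO[Si](c1ccccc1)(c1ccccc1)C(C)(C)C)Oc1ccc(CCCO[Si](c2ccccc2)(c2ccccc2)C(C)(C)C)cc1OC | intermediate
17 | benzylic bromide of 16 with the MOM group exchanged for an aryl TMS ether (epimers at C–Br, aryloxy carbon unchanged) | C[Si](C)(C)Oc1cc(Br)c(cc1OC)C(Br)[C@H](CO[Si](c1ccccc1)(c1ccccc1)C(C)(C)C)Oc1ccc(CCCO[Si](c2ccccc2)(c2ccccc2)C(C)(C)C)cc1OC | intermediate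
18 | (4E)-5-bromo-2-methoxy-4-[(2R)-3-(tert-butyldiphenylsilyloxy)-2-[4-[3-(tert-butyldiphenylsilyloxy)propyl]-2-methoxyphenoxy]propylidene]cyclohexa-2,5-dien-1-one | COC1=C/C(=C\[C@H](CO[Si](c2ccccc2)(c2ccccc2)C(C)(C)C)Oc2ccc(CCCO[Si](c3ccccc3)(c3ccccc3)C(C)(C)C)cc2OC)C(Br)=CC1=O | intermediate
19 | (1S,3S,4S,5R)-10-bromo-4-ethenyl-7-methoxy-3-[3-methoxy-4-(triisopropylsilyloxy)phenyl]-1-[(1S)-2-(tert-butyldiphenylsilyloxy)-1-[4-[3-(tert-butyldiphenylsilyloxy)propyl]-2-methoxyphenoxy]ethyl]-2-oxaspiro[4.5]deca-6,9-dien-8-one (aryl and C10–Br arm on one face of the oxolane; vinyl, side chain and C6=C7 arm on the other) | COC1=C[C@]2(C(Br)=CC1=O)[C@H](C=C)[C@@H](c1ccc(O[Si](C(C)C)(C(C)C)C(C)C)c(OC)c1)O[C@@H]2[C@H](CO[Si](c1ccccc1)(c1ccccc1)C(C)(C)C)Oc1ccc(CCCO[Si](c3ccccc3)(c3ccccc3)C(C)(C)C)cc1OC | intermediate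
20 | (1S,3S,4S,5S)-4-ethenyl analogue of 19 without bromine | COC1=C[C@]2(C=CC1=O)[C@H](C=C)[C@@H](c1ccc(O[Si](C(C)C)(C(C)C)C(C)C)c(OC)c1)O[C@@H]2[C@H](CO[Si](c1ccccc1)(c1ccccc1)C(C)(C)C)Oc1ccc(CCCO[Si](c3ccccc3)(c3ccccc3)C(C)(C)C)cc1OC | intermediate
21 | 4-(1,2-dihydroxyethyl) analogue of 20 (ring configuration as in 20, new carbinol centre not controlled) | COC1=C[C@]2(C=CC1=O)[C@H](C(O)CO)[C@@H](c1ccc(O[Si](C(C)C)(C(C)C)C(C)C)c(OC)c1)O[C@@H]2[C@H](CO[Si](c1ccccc1)(c1ccccc1)C(C)(C)C)Oc1ccc(CCCO[Si](c3ccccc3)(c3ccccc3)C(C)(C)C)cc1OC | intermediate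
22 | (1S,3S,4S,5R)-4-carbaldehyde (spatial arrangement as in 20) | COC1=C[C@]2(C=CC1=O)[C@H](C=O)[C@@H](c1ccc(O[Si](C(C)C)(C(C)C)C(C)C)c(OC)c1)O[C@@H]2[C@H](CO[Si](c1ccccc1)(c1ccccc1)C(C)(C)C)Oc1ccc(CCCO[Si](c3ccccc3)(c3ccccc3)C(C)(C)C)cc1OC | intermediate
23 | (1S,3S,4R,5S)-4-(hydroxymethyl) compound, aryl TIPS ether and two TBDPS ethers still in place | COC1=C[C@]2(C=CC1=O)[C@H](CO)[C@@H](c1ccc(O[Si](C(C)C)(C(C)C)C(C)C)c(OC)c1)O[C@@H]2[C@H](CO[Si](c1ccccc1)(c1ccccc1)C(C)(C)C)Oc1ccc(CCCO[Si](c3ccccc3)(c3ccccc3)C(C)(C)C)cc1OC | intermediate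
24 | (1S,3S,4R,5S)-3-(4-hydroxy-3-methoxyphenyl)-4-(hydroxymethyl)-1-[(1S)-2-hydroxy-1-[4-(3-hydroxypropyl)-2-methoxyphenoxy]ethyl]-7-methoxy-2-oxaspiro[4.5]deca-6,9-dien-8-one (CNP0252711.1) | COC1=C[C@]2(C=CC1=O)[C@H](CO)[C@@H](c1ccc(O)c(OC)c1)O[C@@H]2[C@H](CO)Oc1ccc(CCCO)cc1OC | target

Total step count: 15. Longest linear sequence: 11 steps (6 → 8 → 10 → 14 → 15 → 16 → 18 → 19 → 20 → 22 → 23 → 24, that is steps 4, 5, 7–15). Steps 1–3 and step 6 run in parallel.

Steps most likely to fail

Step 11.
- What may go wrong: the quinone methide may tautomerise to the styryl aryl ether or oligomerise under the basic zwitterion before it is captured. The oxirane may isomerise to the aryl ketone on palladium. Facial control at C1 and C5 may be incomplete.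
- Fallback: the two bond formations are uncoupled. Setting out from 5, Pd(PPh3)4-catalysed 1,4-addition of pivalic acid (THF, 0 °C) opens the oxirane to the (S,E)-hydroxy allyl pivalate F1.
- Its lithium alkoxide (LiHMDS, THF, −78 °C) adds in a 1,6-sense to 18. A buffered quench gives the phenolic benzyl ether F2, whose C1 epimers can be separated by chromatography.
- An intramolecular palladium-catalysed allylic dearomatisation of the para-substituted phenol (Pd2(dba)3, DPEphos, Cs2CO3, THF, rt) then forms C4–C5 and comes back to the route at 19.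

Step 10.
- What may go wrong: hydrogen bromide formed in the flask may erode the silyl ethers, cleavage of the MOM acetal may lag behind bromide formation, and water may add back to the quinone methide during the wash.
- Fallback: an acid-free, base-triggered release. Setting out from 16, acetylation (Ac2O, pyridine, DMAP) gives the benzylic acetate F3.
- ZnBr2/n-PrSH (CH2Cl2, 0 °C) removes the MOM group to give the p-hydroxybenzyl acetate F4.
- Stirring with solid K2CO3 in dry CH2Cl2 causes 1,6-elimination of acetic acid and comes back to the route at 18, without any aqueous contact.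

Step 12.
- What may go wrong: Pd(0) may re-ionise the allylic C4–C5 bond with rearomatisation, the allyl fragment then being trapped by hydride. The tin hydride may also reduce the dienone in a conjugate sense.
- Fallback: the bromine is carried on until the allyl unit is gone and is then removed by a radical chain instead of by palladium. Setting out from 19, Lemieux–Johnson oxidation runs through the bromo diol F5 to the bromo aldehyde F6.
- Low-temperature NaBH4 reduction gives the bromo alcohol F7.
- (Me3Si)3SiH/Et3B/air (toluene, 0 °C) replaces Br by H through the vinyl radical and comes back to the route at 23.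

Further compounds
F1 | step 11 | (2E,4S)-4-hydroxy-4-[3-methoxy-4-(triisopropylsilyloxy)phenyl]but-2-en-1-yl pivalate | CC(C)(C)C(=O)OC/C=C/[C@H](O)c1ccc(O[Si](C(C)C)(C(C)C)C(C)C)c(OC)c1
F2 | step 11 | phenolic benzyl ether from 1,6-addition of F1 to 18 (C1, C3 and side-chain carbon configured as in 19) | CC(C)(C)C(=O)OC/C=C/[C@@H](c1ccc(O[Si](C(C)C)(C(C)C)C(C)C)c(OC)c1)O[C@@H](c1cc(OC)c(O)cc1Br)[C@H](CO[Si](c1ccccc1)(c1ccccc1)C(C)(C)C)Oc1ccc(CCCO[Si](c2ccccc2)(c2ccccc2)C(C)(C)C)cc1OC
F3 | step 10 | benzylic acetate of 16 | COCOc1cc(Br)c(cc1OC)[C@H](OC(C)=O)[C@H](CO[Si](c1ccccc1)(c1ccccc1)C(C)(C)C)Oc1ccc(CCCO[Si](c2ccccc2)(c2ccccc2)C(C)(C)C)cc1OC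
F4 | step 10 | p-hydroxybenzyl acetate (F3 without MOM group) | Oc1cc(Br)c(cc1OC)[C@H](OC(C)=O)[C@H](CO[Si](c1ccccc1)(c1ccccc1)C(C)(C)C)Oc1ccc(CCCO[Si](c2ccccc2)(c2ccccc2)C(C)(C)C)cc1OC
F5 | step 12 | 10-bromo 4-(1,2-dihydroxyethyl) spirodienone (not isolated) | COC1=C[C@]2(C(Br)=CC1=O)[C@H](C(O)CO)[C@@H](c1ccc(O[Si](C(C)C)(C(C)C)C(C)C)c(OC)c1)O[C@@H]2[C@H](CO[Si](c1ccccc1)(c1ccccc1)C(C)(C)C)Oc1ccc(CCCO[Si](c3ccccc3)(c3ccccc3)C(C)(C)C)cc1OC
F6 | step 12 | 10-bromo spirodienone 4-carbaldehyde | COC1=C[C@]2(C(Br)=CC1=O)[C@H](C=O)[C@@H](c1ccc(O[Si](C(C)C)(C(C)C)C(C)C)c(OC)c1)O[C@@H]2[C@H](CO[Si](c1ccccc1)(c1ccccc1)C(C)(C)C)Oc1ccc(CCCO[Si](c3ccccc3)(c3ccccc3)C(C)(C)C)cc1OC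
F7 | step 12 | 10-bromo 4-(hydroxymethyl) spirodienone | COC1=C[C@]2(C(Br)=CC1=O)[C@H](CO)[C@@H](c1ccc(O[Si](C(C)C)(C(C)C)C(C)C)c(OC)c1)O[C@@H]2[C@H](CO[Si](c1ccccc1)(c1ccccc1)C(C)(C)C)Oc1ccc(CCCO[Si](c3ccccc3)(c3ccccc3)C(C)(C)C)cc1OC
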